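How much product, starting material and reagent stand in the violet flask at 5.0 h? You can treat the three as one ledger: the starting material, at 0.46 M against 0.483 M of reagent, is the limiting reagent, and each of its moles is entered as still free, turned into product, or held on the catalyst.

common to all: starting material 0.46 M; reagent 1.05 equiv
- violet: free catalyst 2 mol%; the very flask that is asked about, followed so far
- green: free catalyst 3 mol%; run made earlier
- flask: free catalyst 2 mol%; time 5.0 h

| run | time / min | product / % | starting material / % |
|---|---|---|---|
| violet | 8.00 | 0 | 97 |
| violet | 15.0 | 5 | 98 |
| violet | 25.0 | 4 | 92 |
| violet | 50.0 | 13 | 86 |
| violet | 90.0 | 17 | 79 |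
| green | 10.0 | 1 | 93 |
| green | 20.0 | 6 | 90 |
| green | 30.0 | 12 | 87 |
| green | 60.0 | 18 | 77 |
| green | 120 | 41 | 59 |

(readings scatter by 1.5 percentage points)

- concentration of product at 5.0 h, in M
- concentration of starting material at 5.0 h, in M
- concentration of reagent at 5.0 h, in M



You can read the third entry from the runs. Add product and starting material at each reading and average over a run, and the books fall short by 1.80% in the violet run and by 3.20% in the green run, a wider gap at the higher loading, though each reading carries a scatter of 1.5 percentage points. So you book the gap as the catalyst's hold, the starting material tied up if each catalyst charged carries one mole of it 0.00920 M in the violet flask. Your own commitment is this ledger rather than a product figure: once you have [product], [starting material] is the charge less [product] less the hold, and [reagent] is its charge less [product], less some part of the hold.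

The forecast gives [product] 0.253 M (from 0.21 M to 0.295 M), [starting material] 0.198 M and [reagent] 0.23 M, saying “I take about 55% product and 43% starting material”. Its [product] put through your ledger leaves 0.198 M of starting material.

The flask gives [product] 0.272 M, [starting material] 0.179 M and [reagent] 0.208 M, each within the forecast's tolerance.

    2 free catalyst → spent catalyst (k = 0.0987 L mol⁻¹ min⁻¹)
    starting material + free catalyst → catalyst intermediate A (k = 54.6 L mol⁻¹ min⁻¹)
    reagent + catalyst intermediate B → catalyst intermediate C (k = 0.688 L mol⁻¹ min⁻¹)
    catalyst intermediate A → catalyst intermediate B (k = 2.02 min⁻¹)
    catalyst intermediate C ⇌ catalyst intermediate D (K = 0.507, k = 0.242 min⁻¹)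
    catalyst intermediate D → free catalyst + product (k = 3.18 min⁻¹)

At 5.00 h the four catalyst intermediates together stand at 99.2% of the catalyst charged, so the hold entry is 0.00912 M. Left ten times as long, this flask reaches 0.460 M of product, against 0.317 M with reagent kept from wearing away, so the time allowed is a larger effect on [product] at 0.272 M than that wearing away .

In the neighbour flask read at 3.0 h, [product] of 0.174 M and the same hold leave 0.277 M of starting material, and the computed [starting material] there is 0.277 M.

The numbers in the tables are calculated for substances that don't exist.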